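Two flasks stopped early.

| setting | Friday's | Saturday's | birch | cedar |
|---|---|---|---|---|
| substrate | 0.15 M | 0.10 M | 0.10 M | 0.10 M |
| coupling partner | 0.95 equiv | 0.95 equiv | 0.950 equiv | 0.240 equiv |
| free catalyst | 2 mol% | 1 mol% | 2 mol% | 2 mol% |
| temperature | 70 °C | 70 °C | 70 °C | 50 °C |
| remark | run made earlier | run made earlier |  |  |
| time |  |  | 80 min | 80 min |

- Friday's (time / min: target / %, substrate / %): 6.00: 24, 75; 15.0: 24, 75; 20.0: 23, 74; 30.0: 23, 72; 40.0: 23, 73; 50.0: 24, 76
- Saturday's (time / min: target / %, substrate / %): 2.50: 7, 93; 8.00: 16, 83; 15.0: 20, 78; 20.0: 19, 82; 30.0: 20, 82; 40.0: 18, 81; 50.0: 19, 78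

(scatter of a reading: 1.5 percentage points)

- the flask that ends with the higher amount of target, in percent of the substrate charged, or "neither" when 2 percentage points or less lies between them (birch / cedar / neither)
- final target, as a percentage of the substrate charged, in birch
- final target, as a percentage of the substrate charged, in cedar

- the earlier runs do not show what temperature does; that part of a forecast is a guess

- Friday's flask levels off near 0.0352 M of target and Saturday's near 0.0192 M, while their last readings still show 76% and 78% of substrate.
- The reckoning here assumes that coupling partner, the limiting reagent, has a second sink, second order in itself, and that the catalytic cycle in steady state spends partner at a steady rate proportional to the catalyst concentration; target then stops when partner stops.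
- Those two rates have two limits: a small partner charge passes over into target, and a large one ends at a ceiling that grows as the square root of the catalyst concentration.
- As an interpolation of this reckoning, the inverse squares of partner charge and ceiling add to give the inverse square of final target.
- The partner tolerance, the squared ceiling divided by the catalyst concentration, reads 0.384 M on Saturday's readings and 0.441 M on Friday's, on average 0.413 M.
- With this tolerance and their equal catalyst concentration, birch and cedar are both reckoned with a ceiling of 0.0287 M, so birch should end at 27.5% and cedar at 18.4%, birch higher.
- Holding the tolerance unchanged at 50 °C is a guess, since the earlier runs show nothing about temperature.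
- The forecast reads the plateaus as an equilibrium: “Birch repeats Saturday's concentrations with more catalyst, so it reaches the same plateau”. It gives 19.5% for birch and 9% for cedar, with birch higher; the reckoning above differs, putting birch above Saturday's plateau.

- Birch ends at 25.8% and cedar at 17.4%, so birch holds more target.

    substrate + free catalyst → catalyst intermediate A (k = 1.03 M⁻¹ s⁻¹, Ea = 37.0 kJ mol⁻¹)
    catalyst intermediate C → free catalyst + target (k = 0.331 s⁻¹, Ea = 79.0 kJ mol⁻¹)
    coupling partner + catalyst intermediate A → catalyst intermediate B (k = 13.9 M⁻¹ s⁻¹, Ea = 44.0 kJ mol⁻¹)
    2 coupling partner → self-condensation product (k = 0.138 M⁻¹ s⁻¹, Ea = 66.0 kJ mol⁻¹)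
    catalyst intermediate B → catalyst intermediate C (k = 0.258 s⁻¹, Ea = 93.0 kJ mol⁻¹)
    (constants at 70 °C)

- Cedar's coupling partner stands at 0% of its charge after 80.0 min, and its 0.0240 M charge divides into 0.0174 M as target and 0.00663 M as self-condensation product. The tolerance of 0.413 M, applied to a neighbour of cedar charged with 0.410 equiv, gives 23.5%, and that neighbour ends at 22.3%.

The earlier runs and the new flask are simulated for an exercise.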